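The γ-lactone (ring A) is cut at both bonds of its CH2–CH2 unit: quaternary C-2–C-3 and C-4–C-5 (C-5 is the lactone carbonyl). This exploits the fact that C-2 of ring A (ring O, CO2H) and the adjacent side-chain CH(CO2H) form a hidden L-malic acid. C-2 can therefore be a chiral α-hydroxy-acid enolate, C-3/C-4 a vinyl unit and C-5 carbon dioxide. In one operation the lithium enolate of a cis-2-tert-butyl-dioxolanone, made from Fráter–Seebach-allylated L-malate, adds to phenyl vinyl sulfone anti to tert-butyl, and the sulfonyl carbanion is carboxylated. Acid then closes ring A; desulfonylation, cross-metathesis with an alkenyl D-malate and hydrogenation finish.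

Key step: step 4

Assumption: the sulfonyl-bearing carbon (compounds 10–13) and the new alkene (21) are carried as stereoisomer mixtures and left open in the SMILES, because steps 6 and 10 erase them.

Step 1
Reactants: 1 diethyl (2S)-2-hydroxybutanedioate (diethyl L-malate); 2 3-bromoprop-1-ene (allyl bromide)
Product: 4 diethyl (2S,3R)-2-hydroxy-3-(prop-2-en-1-yl)butanedioate, via dilithium alkoxide enolate 3 (not isolated)
Conditions: LiN(iPr)2 (2.1 equiv), THF, −78 → −20 °C; 2 (1.3 equiv), −78 → −5 °C; AcOH quench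
Reagents that add atoms: none
Why: Fráter–Seebach alkylation: the chelated dilithium alkoxide–enolate 3 should be allylated on the face opposite its oxygen-bearing stereocentre, which sets C-3 anti to the hydroxyl (2S,3R) and leaves C-2 untouched.

Step 2
Reactants: 4 diethyl (2S,3R)-2-hydroxy-3-(prop-2-en-1-yl)butanedioate
Product: 5 (2S,3R)-2-hydroxy-3-(prop-2-en-1-yl)butanedioic acid
Conditions: KOH (2.5 equiv), EtOH/H2O, 0 °C → rt; then HCl (pH 1)
Reagents that add atoms: potassium hydroxide, [K+].[OH-]
Why: Saponification (acyl substitution by hydroxide) of both ethyl esters should be faster than enolisation, and the dicarboxylate formed no longer enolises, so both stereocentres are kept.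

Step 3
Reactants: 5 (2S,3R)-2-hydroxy-3-(prop-2-en-1-yl)butanedioic acid
Product: 6 (2R)-2-[(2S,4S)-2-tert-butyl-5-oxo-1,3-dioxolan-4-yl]pent-4-enoic acid
Conditions: pivaldehyde (3 equiv), TsOH·H2O (cat.), H2SO4 (cat.), pentane, reflux, Dean–Stark trap; cis isomer purified by crystallisation or chromatography
Reagents that add atoms: 2,2-dimethylpropanal (pivaldehyde), CC(C)(C)C=O
Why: Acid-catalysed acetalisation of the α-hydroxy acid half should close the five-membered dioxolanone in preference to the six-membered ring of the β-carboxyl, and under equilibrating conditions the cis acetal, with tert-butyl and side chain both pseudo-equatorial, is favoured, which sets the acetal carbon as 2S.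

Step 4
Reactants: 6 (2R)-2-[(2S,4S)-2-tert-butyl-5-oxo-1,3-dioxolan-4-yl]pent-4-enoic acid; 7 phenyl vinyl sulfone; 8 carbon dioxide
Product: 11 (2R)-2-{(2S,4S)-2-tert-butyl-4-[2-carboxy-2-(phenylsulfonyl)ethyl]-5-oxo-1,3-dioxolan-4-yl}pent-4-enoic acid, via dilithium carboxylate enolate 9 (not isolated), via dilithium sulfonyl carbanion 10 (not isolated)
Conditions: LiN(iPr)2 (2.2 equiv), THF/DMPU, −78 °C; 7 (1.05 equiv) in THF added slowly, −78 °C; CO2 (dry gas), −78 °C; cold 1 M HCl
Reagents that add atoms: none
Why: LiN(iPr)2 gives the carboxylate–enolate 9, whose carboxylate shields the side-chain CH from deprotonation; the enolate carbon adds to the terminal carbon of phenyl vinyl sulfone (first C–C bond, C-2–C-3 of the later ring A), and the sulfonyl carbanion 10 so formed, which diisopropylamine cannot protonate, attacks CO2 (second C–C bond, C-4–C-5). The closest known reaction types are the Michael addition of pivaldehyde-dioxolanone enolates (self-regeneration of stereocentres) and the tandem conjugate addition–electrophile trapping of vinyl sulfones, finished by the ordinary carboxylation of a lithiated sulfone. No ring is closed in this step; ring A closes in step 5 by lactonisation onto the carboxyl made here. The new quaternary stereocentre is controlled by the acetal centre: the sulfone approaches the planar enolate anti to tert-butyl, so the CH2 group takes the place of the former hydrogen (retention, 4S in 11), while the sulfonyl-bearing carbon forms unselectively and is erased in step 6. The step needs the vinyl sulfone to be consumed by the enolate and not by carbanion 10 (secured by slow addition of one equivalent at −78 °C), and it needs C-carboxylation before the carbanion is lost (secured by the fast reaction of CO2 with a localised carbanion and a cold acidic quench).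

Step 5
Reactants: 11 (2R)-2-{(2S,4S)-2-tert-butyl-4-[2-carboxy-2-(phenylsulfonyl)ethyl]-5-oxo-1,3-dioxolan-4-yl}pent-4-enoic acid
Product: 13 (2R)-2-[(2S)-2-carboxy-5-oxo-4-(phenylsulfonyl)oxolan-2-yl]pent-4-enoic acid, via ring-opened hydroxy triacid 12 (not isolated)
Conditions: 2 M aq. HCl/1,4-dioxane (1:1), 50 °C; concentrate from toluene
Reagents that add atoms: none
Why: Acid-catalysed hydrolysis of the acetal ester should release pivaldehyde and the tertiary alcohol 12, which lactonises (5-exo-trig acyl substitution) onto the sulfonyl-activated carboxyl, the only carboxyl that gives an unstrained ring, so ring A closes without touching the stereocentres.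

Step 6
Reactants: 13 (2R)-2-[(2S)-2-carboxy-5-oxo-4-(phenylsulfonyl)oxolan-2-yl]pent-4-enoic acid
Product: 14 (2R)-2-[(2S)-2-carboxy-5-oxooxolan-2-yl]pent-4-enoic acid
Conditions: SmI2 (5 equiv), THF/MeOH, −78 °C
Reagents that add atoms: none
Why: Reductive desulfonylation: electron transfer from SmI2 to the α-sulfonyl lactone should expel benzenesulfinate, and MeOH protonates the samarium enolate, which turns the sulfonyl-bearing carbon into CH2 and leaves alkene, acids and both stereocentres alone.

Step 7
Reactants: 14 (2R)-2-[(2S)-2-carboxy-5-oxooxolan-2-yl]pent-4-enoic acid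
Product: 15 benzyl (2S)-2-[(2R)-1-(benzyloxy)-1-oxopent-4-en-2-yl]-5-oxooxolane-2-carboxylate
Conditions: BnBr (2.4 equiv), Cs2CO3 (1.1 equiv), DMF, 0 °C → rt
Reagents that add atoms: benzyl bromide, BrCc1ccccc1
Why: SN2 O-alkylation of the two caesium carboxylates should give the dibenzyl ester, carbonate being too weak a base to enolise an ester or open the lactone.

Step 8
Reactants: 16 (2R)-2-hydroxybutanedioic acid (D-malic acid); 17 non-8-en-1-ol
Product: 20 (3R)-3-hydroxy-4-(non-8-en-1-yloxy)-4-oxobutanoic acid, via O-trifluoroacetyl malic anhydride 18 (not isolated), via O-trifluoroacetyl half ester 19 (not isolated)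
Conditions: (CF3CO)2O (2.5 equiv), 0 °C → rt, then evaporate; 17 (0.9 equiv), CH2Cl2, rt; then H2O/THF, rt
Reagents that add atoms: none
Why: Anhydride alcoholysis: the alcohol should attack the anhydride carbonyl next to the trifluoroacetoxy-bearing carbon, the more electrophilic one, to give the 1-ester with the 4-carboxyl free, and water then cleaves the labile trifluoroacetate without touching the stereocentre.

Step 9
Reactants: 15 benzyl (2S)-2-[(2R)-1-(benzyloxy)-1-oxopent-4-en-2-yl]-5-oxooxolane-2-carboxylate; 20 (3R)-3-hydroxy-4-(non-8-en-1-yloxy)-4-oxobutanoic acid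
Product: 21 (3R)-4-{[(11R)-12-(benzyloxy)-11-[(2S)-2-[(benzyloxy)carbonyl]-5-oxooxolan-2-yl]-12-oxododec-8-en-1-yl]oxy}-3-hydroxy-4-oxobutanoic acid (E/Z mixture)
Conditions: RuCl2(=CHPh)(PCy3)(H2IMes) (second-generation Grubbs catalyst, 5 mol%), 1,4-benzoquinone (10 mol%), 20 (3 equiv), CH2Cl2, 40 °C
Reagents that add atoms: none
Why: Olefin cross-metathesis of two unhindered terminal alkenes should be driven to the cross product by the excess of 20 and the loss of ethene, the ruthenium carbene tolerating acid, hydroxyl, esters and lactone, with the alkene geometry of no consequence.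

Step 10
Reactants: 21 (3R)-4-{[(11R)-12-(benzyloxy)-11-[(2S)-2-[(benzyloxy)carbonyl]-5-oxooxolan-2-yl]-12-oxododec-8-en-1-yl]oxy}-3-hydroxy-4-oxobutanoic acid
Product: 22 (2R)-2-[(2S)-2-carboxy-5-oxooxolan-2-yl]-12-{[(2R)-3-carboxy-2-hydroxypropanoyl]oxy}dodecanoic acid (target)
Conditions: H2 (1 atm), 10% Pd/C, EtOAc, rt
Reagents that add atoms: none
Why: Heterogeneous hydrogenation should saturate the alkene and hydrogenolysis should cleave both benzyl esters, while the alkyl malate ester, the lactone and all three stereocentres are inert to these conditions.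

Compound list
1 | diethyl (2S)-2-hydroxybutanedioate (diethyl L-malate) | CCOC(=O)C[C@H](O)C(=O)OCC | starting material
2 | 3-bromoprop-1-ene (allyl bromide) | C=CCBr | starting material
3 | dilithium alkoxide enolate of 1 | [O-][C@H](C(=O)OCC)C=C([O-])OCC.[Li+].[Li+] | intermediate
4 | diethyl (2S,3R)-2-hydroxy-3-(prop-2-en-1-yl)butanedioate | O[C@H](C(=O)OCC)[C@@H](CC=C)C(=O)OCC | intermediate
5 | (2S,3R)-2-hydroxy-3-(prop-2-en-1-yl)butanedioic acid | O[C@H](C(=O)O)[C@@H](CC=C)C(=O)O | intermediate
6 | (2R)-2-[(2S,4S)-2-tert-butyl-5-oxo-1,3-dioxolan-4-yl]pent-4-enoic acid | CC(C)(C)[C@H]1O[C@@H]([C@@H](CC=C)C(=O)O)C(=O)O1 | intermediate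
7 | phenyl vinyl sulfone | C=CS(=O)(=O)c1ccccc1 | starting material
8 | carbon dioxide | O=C=O | starting material
9 | dilithium carboxylate enolate of 6 | CC(C)(C)[C@H]1OC(=C([O-])O1)[C@@H](CC=C)C(=O)[O-].[Li+].[Li+] | intermediate
10 | dilithium salt of the α-sulfonyl carbanion formed by addition of 9 to 7 | CC(C)(C)[C@H]1O[C@]([C@@H](CC=C)C(=O)[O-])(C[CH-]S(=O)(=O)c2ccccc2)C(=O)O1.[Li+].[Li+] | intermediate
11 | (2R)-2-{(2S,4S)-2-tert-butyl-4-[2-carboxy-2-(phenylsulfonyl)ethyl]-5-oxo-1,3-dioxolan-4-yl}pent-4-enoic acid | CC(C)(C)[C@H]1O[C@]([C@@H](CC=C)C(=O)O)(CC(C(=O)O)S(=O)(=O)c2ccccc2)C(=O)O1 | intermediate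
12 | (3S,4R)-3-hydroxy-1-(phenylsulfonyl)hept-6-ene-1,3,4-tricarboxylic acid | C=CC[C@@H](C(=O)O)[C@](O)(C(=O)O)CC(C(=O)O)S(=O)(=O)c1ccccc1 | intermediate
13 | (2R)-2-[(2S)-2-carboxy-5-oxo-4-(phenylsulfonyl)oxolan-2-yl]pent-4-enoic acid | C=CC[C@@H](C(=O)O)[C@]1(C(=O)O)CC(S(=O)(=O)c2ccccc2)C(=O)O1 | intermediate
14 | (2R)-2-[(2S)-2-carboxy-5-oxooxolan-2-yl]pent-4-enoic acid | C=CC[C@@H](C(=O)O)[C@]1(C(=O)O)CCC(=O)O1 | intermediate
15 | benzyl (2S)-2-[(2R)-1-(benzyloxy)-1-oxopent-4-en-2-yl]-5-oxooxolane-2-carboxylate | C=CC[C@@H](C(=O)OCc1ccccc1)[C@]2(C(=O)OCc3ccccc3)CCC(=O)O2 | intermediate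
16 | (2R)-2-hydroxybutanedioic acid (D-malic acid) | O=C(O)C[C@@H](O)C(=O)O | starting material
17 | non-8-en-1-ol | C=CCCCCCCCO | starting material
18 | (3R)-2,5-dioxooxolan-3-yl trifluoroacetate | O=C1C[C@@H](OC(=O)C(F)(F)F)C(=O)O1 | intermediate
19 | (3R)-4-(non-8-en-1-yloxy)-4-oxo-3-[(trifluoroacetyl)oxy]butanoic acid | O=C(O)C[C@@H](OC(=O)C(F)(F)F)C(=O)OCCCCCCCC=C | intermediate
20 | (3R)-3-hydroxy-4-(non-8-en-1-yloxy)-4-oxobutanoic acid | O=C(O)C[C@@H](O)C(=O)OCCCCCCCC=C | intermediate
21 | (3R)-4-{[(11R)-12-(benzyloxy)-11-[(2S)-2-[(benzyloxy)carbonyl]-5-oxooxolan-2-yl]-12-oxododec-8-en-1-yl]oxy}-3-hydroxy-4-oxobutanoic acid | O=C(O)C[C@@H](O)C(=O)OCCCCCCCC=CC[C@@H](C(=O)OCc1ccccc1)[C@]2(C(=O)OCc3ccccc3)CCC(=O)O2 | intermediate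
22 | (2R)-2-[(2S)-2-carboxy-5-oxooxolan-2-yl]-12-{[(2R)-3-carboxy-2-hydroxypropanoyl]oxy}dodecanoic acid | O=C(O)C[C@@H](O)C(=O)OCCCCCCCCCC[C@@H](C(=O)O)[C@]1(C(=O)O)CCC(=O)O1 | target

Total step count: 10. Longest linear sequence: 9 (steps 1–7, 9 and 10; step 8 is the side branch).

Steps most likely to fail

Step 4. The vinyl sulfone may be consumed by anionic chain growth from carbanion 10 before CO2 is admitted, or the lithium sulfonylacetate may lose CO2 again during work-up. The fallback sets out from 6 and replaces the sulfone by a carboxyl-based activating group that leaves as CO2. The same dianion 9 is added to tert-butyl acrylate at −78 °C; its hindered ester enolate is less prone to a second addition. That enolate is carboxylated with CO2 to give the malonic half ester (2R)-2-{(2S,4S)-2-tert-butyl-4-[3-tert-butoxy-2-carboxy-3-oxopropyl]-5-oxo-1,3-dioxolan-4-yl}pent-4-enoic acid F1. TFA/H2O at rt should cleave the tert-butyl ester and the acetal and close ring A to (2R)-2-[(2S)-2,4-dicarboxy-5-oxooxolan-2-yl]pent-4-enoic acid F2. Warming in toluene (90 °C) decarboxylates the malonic unit, and the fallback comes back to the route at 14, so steps 5 and 6 are not needed.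

Step 9. The metathesis may take a statistical course (homodimerisation of 15, slow turnover through chelation by the hydroxy acid of 20), and alkene migration would shorten the chain. The fallback sets out from 15 and makes the malate ester bond after the C=C bond instead of before it. Metathesis of 15 with a large excess (8 equiv) of the plain alkenol 17, under the same catalyst and with benzoquinone, should give benzyl (2S)-2-[(2R)-1-(benzyloxy)-12-hydroxy-1-oxododec-4-en-2-yl]-5-oxooxolane-2-carboxylate F3; recovered homodimer of 15 is returned to the same reaction. Acylation of F3 with anhydride 18 (CH2Cl2, rt) gives the O-trifluoroacetyl derivative of 21 F4, and stirring with H2O/THF cleaves the trifluoroacetate, so the fallback comes back at 21.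

Step 5. The sulfonylacetic acid unit may decarboxylate in warm acid before the ring closes. The fallback sets out from 11 and removes the sulfone first. SmI2/HMPA/THF at −20 °C (reductive cleavage of an alkyl phenyl sulfone) should give (2R)-2-[(2S,4S)-2-tert-butyl-4-(2-carboxyethyl)-5-oxo-1,3-dioxolan-4-yl]pent-4-enoic acid F5, an ordinary propanoic acid that cannot lose CO2. 2 M aq. HCl/1,4-dioxane at 50 °C then opens the acetal to (3S,4R)-3-hydroxyhept-6-ene-1,3,4-tricarboxylic acid F6, which lactonises on concentration, and the fallback comes back at 14.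

Further compounds
F1 | step 4 | (2R)-2-{(2S,4S)-2-tert-butyl-4-[3-tert-butoxy-2-carboxy-3-oxopropyl]-5-oxo-1,3-dioxolan-4-yl}pent-4-enoic acid | CC(C)(C)[C@H]1O[C@]([C@@H](CC=C)C(=O)O)(CC(C(=O)O)C(=O)OC(C)(C)C)C(=O)O1
F2 | step 4 | (2R)-2-[(2S)-2,4-dicarboxy-5-oxooxolan-2-yl]pent-4-enoic acid | C=CC[C@@H](C(=O)O)[C@]1(C(=O)O)CC(C(=O)O)C(=O)O1
F3 | step 9 | benzyl (2S)-2-[(2R)-1-(benzyloxy)-12-hydroxy-1-oxododec-4-en-2-yl]-5-oxooxolane-2-carboxylate | OCCCCCCCC=CC[C@@H](C(=O)OCc1ccccc1)[C@]2(C(=O)OCc3ccccc3)CCC(=O)O2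
F4 | step 9 | O-trifluoroacetyl derivative of 21 | O=C(O)C[C@@H](OC(=O)C(F)(F)F)C(=O)OCCCCCCCC=CC[C@@H](C(=O)OCc1ccccc1)[C@]2(C(=O)OCc3ccccc3)CCC(=O)O2
F5 | step 5 | (2R)-2-[(2S,4S)-2-tert-butyl-4-(2-carboxyethyl)-5-oxo-1,3-dioxolan-4-yl]pent-4-enoic acid | CC(C)(C)[C@H]1O[C@]([C@@H](CC=C)C(=O)O)(CCC(=O)O)C(=O)O1
F6 | step 5 | (3S,4R)-3-hydroxyhept-6-ene-1,3,4-tricarboxylic acid | C=CC[C@@H](C(=O)O)[C@](O)(C(=O)O)CCC(=O)O
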